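(The numbers in the tables are simulated for an exercise.)

- north-east: substrate 30 mM; reagent 50 mM; free catalyst 70 µM; impurity 9.7 µM; run made earlier
- flask: substrate 20 mM; reagent 50.0 mM; free catalyst 70 µM; impurity 9.7 µM; time 1.5 h

- north-east (time / min: product / %, substrate / %): 1.00: 0.5, 97.8; 3.00: 2.3, 97.1; 5.00: 8.1, 95.0; 8.00: 8.4, 89.1; 10.0: 11.1, 90.1; 15.0: 15.3, 83.6; 20.0: 22.6, 77.4

(each reading ± 1 percentage point)

- what was read earlier has a scatter of 1 percentage point, one standard deviation
- steps thought possible: reagent + free catalyst -> catalyst intermediate A; catalyst intermediate A -> catalyst intermediate B; substrate + catalyst intermediate B -> catalyst intermediate C; catalyst intermediate C -> free catalyst + product; free catalyst + impurity -> spent catalyst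

* concentration of product at 1.5 h, in mM
* concentration of substrate at 1.5 h, in mM

I started from the late end of this flask, at 1.5 h, and reckoned the fraction of substrate left rather than the fraction made. In the north-east run the substrate reading fell to 77.4% by 20.0 min. I let each impurity take one free catalyst, which gave 60.3 µM of live catalyst in both flasks.

My bench rule was that live catalyst works at a constant turnover frequency, the substrate consumed per unit of live catalyst per minute: 5.62 min⁻¹, a reading that carries the scatter. The fraction left is then one minus turnover frequency times live catalyst times time, over the substrate charged.

By my rule that fraction came to zero in this flask at 59.0 min, earlier than 1.5 h, so the rule gave no remainder to report at the asked time. The border of the rule lay nearer than that: the charge of this flask was 0.861 of the substrate at the last reading of the north-east run, so this flask started below the substrate that reading showed. I committed to product close to the charge and a small remainder of substrate that the rule could not number. The forecast did number it, with 17 mM of product and 3 mM of substrate, judging that “the straightness hints at saturation”.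

The flask gave 19.6 mM of product and 0.411 mM of substrate.

    reagent + free catalyst → catalyst intermediate A (k = 6220 M⁻¹ min⁻¹)
    catalyst intermediate A → catalyst intermediate B (k = 7.95 min⁻¹)
    substrate + catalyst intermediate B → catalyst intermediate C (k = 1690 M⁻¹ min⁻¹)
    catalyst intermediate C → free catalyst + product (k = 33.7 min⁻¹)
    free catalyst + impurity → spent catalyst (k = 25100 M⁻¹ s⁻¹)

The turnover frequency of 5.62 min⁻¹ had put the end of the substrate at 59.0 min, yet 0.411 mM of substrate remained in this flask at 1.5 h. In this flask at 0.150 h catalyst intermediate B took up substrate with a pseudo-first-order constant of 29.0 min⁻¹, above the 7.95 min⁻¹ of the turning of catalyst intermediate A into catalyst intermediate B, and 56.0% of the catalyst stood as catalyst intermediate A against 15.4% as catalyst intermediate B. At 1.50 h that constant in this flask was 0.694 min⁻¹, below 7.95 min⁻¹, and catalyst intermediate B was the resting state, 77.4% against 6.85%.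

In the neighbour charged with 0.028 mM of free catalyst, I reckoned live catalyst at 18.3 µM, and by my rule 5.62 min⁻¹ left a fraction of substrate of 53.7% at 1.5 h. The computed neighbour held 11.6 mM of substrate, 57.9% of its charge.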